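A direct plan would hydroxylate 1-(3-benzyloxy-2-hydroxy-4-methoxyphenyl)ethanone A1 with persulfate to the 2,5-dihydroxyacetophenone A2, C-acylate its trianion with 3-benzyloxy-4-methoxybenzoyl chloride A3 to the 1,3-diketone A4, oxidise this anodically to the acylquinone A5, whose enol oxygen would close ring C at O1–C8a to the 5,8-dihydroxyflavone A6, and methylate O8 to the 5-hydroxy-7,8-dimethoxyflavone A7 before hydrogenolysis. Its weakest steps would be the persulfate hydroxylation (low conversion; acid hydrolysis of the aryl sulfate beside a benzyl ether), the anodic oxa-Michael ring closure (no precedent; product as oxidisable as substrate) and the trianion C-acylation (competing O-acylation of two phenoxides).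

The route disconnects ring C at its carbonyl carbon: C4 is carbon monoxide, and a palladium-catalysed carbonylative annulation joins it to the iodinated C4a of a complete ring A and to the terminal carbon of an arylacetylene, then closes O1–C2, all in one operation. Ring A exploits its own pattern: in the triol from Thiele–Winter acetoxylation of 2,3-dimethoxybenzoquinone only the future O5 and O6 are vicinal, so a diphenylmethylene ketal leaves the future O1 as the single free hydroxyl and the future C4a as the single free carbon. No acetophenone, persulfate oxidation, polyanion acylation, oxidative O-closure or late methylation remains.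

Key step: step 6

Remark: compounds 1, 7 and 9 are taken as commercial; triol 4 is air-sensitive and would be carried on under nitrogen without isolation; enaminone 11 is drawn as its E isomer, and either geometry should cyclise.

**Step 1**
Reactants: 1 2,3-dimethoxyphenol
Product: 2 2,3-dimethoxy-1,4-benzoquinone
Conditions: ON(SO3K)2 (2.2 equiv), aq KH2PO4, acetone, 0 °C to rt
Reagents that add atoms: potassium nitrosodisulfonate (Fremy's salt), [K+].[K+].[O]N(S(=O)(=O)[O-])S(=O)(=O)[O-]
Why: Teuber oxidation, in which the phenoxyl radical made by the first equivalent is trapped at its free para carbon by the oxygen of a second nitroxyl radical and loss of imidodisulfonate leaves the para-quinone.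

**Step 2**
Reactants: 2 2,3-dimethoxy-1,4-benzoquinone
Product: 3 5,6-dimethoxybenzene-1,2,4-triyl triacetate
Conditions: Ac2O, H2SO4 (cat.), rt to 40 °C; ice water
Reagents that add atoms: acetic anhydride, CC(=O)OC(C)=O
Why: Thiele–Winter acetoxylation, in which the protonated quinone takes up acetate by 1,4-addition at one of its two equivalent CH carbons and enolisation with O-acetylation gives the triacetate, so no regiochemical question arises.

**Step 3**
Reactants: 3 5,6-dimethoxybenzene-1,2,4-triyl triacetate
Product: 5 6,7-dimethoxy-2,2-diphenyl-1,3-benzodioxol-5-ol, via 5,6-dimethoxybenzene-1,2,4-triol 4 (not isolated)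
Conditions: HCl (cat.), MeOH, reflux, N2; evaporate; then Ph2CCl2 (1.1 equiv), Ph2O, 170 °C, N2 stream
Reagents that add atoms: dichlorodiphenylmethane, ClC(Cl)(c1ccccc1)c1ccccc1
Why: acid-catalysed transesterification frees the triol, and ketalisation of a catechol with a gem-dichloride then takes the only vicinal pair of hydroxyls into a five-membered ring, whereas the lone hydroxyl can give at most an α-chloro ether that reverts to the phenol on aqueous work-up.

**Step 4**
Reactants: 5 6,7-dimethoxy-2,2-diphenyl-1,3-benzodioxol-5-ol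
Product: 6 4-iodo-6,7-dimethoxy-2,2-diphenyl-1,3-benzodioxol-5-ol
Conditions: NIS (1.05 equiv), dry MeCN, −20 to 0 °C, dark
Reagents that add atoms: N-iodosuccinimide, O=C1CCC(=O)N1I
Why: electrophilic aromatic iodination of a phenol at its one unsubstituted ring carbon, which is ortho to the hydroxyl and to a ring oxygen and para to a methoxy group, run cold in a dry aprotic solvent to keep the electron-rich phenol from being oxidised.

**Step 5**
Reactants: 7 3-benzyloxy-4-methoxybenzaldehyde
Product: 8 2-benzyloxy-4-ethynyl-1-methoxybenzene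
Conditions: dimethyl (1-diazo-2-oxopropyl)phosphonate (1.2 equiv), K2CO3 (2 equiv), MeOH, rt
Reagents that add atoms: dimethyl (1-diazo-2-oxopropyl)phosphonate, COP(=O)(OC)C(=[N+]=[N-])C(C)=O
Why: Seyferth–Gilbert homologation in its Ohira–Bestmann form, in which methanolysis of the acetyl group frees the diazomethylphosphonate anion and its Horner–Wadsworth–Emmons addition to the aldehyde, loss of N2 and a 1,2-hydride shift give the terminal alkyne under conditions harmless to aryl ethers.

**Step 6**
Reactants: 6 4-iodo-6,7-dimethoxy-2,2-diphenyl-1,3-benzodioxol-5-ol; 8 2-benzyloxy-4-ethynyl-1-methoxybenzene; 9 carbon monoxide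
Product: 12 2-(3-benzyloxy-4-methoxyphenyl)-7,8-dimethoxy-5,6-(diphenylmethylenedioxy)chromen-4-one, via hydroxyaryl ynone 10 (not isolated), via diethylamino enone 11 (not isolated)
Conditions: PdCl2(PPh3)2 (5 mol %), CO (5 bar), Et2NH (10 equiv), DMF, 90 °C
Reagents that add atoms: carbon monoxide (9), [C-]#[O+]
Why: Zerovalent palladium, formed from the dichloride under CO and amine, inserts into the C–I bond of 6, CO insertion gives an aroylpalladium iodide, and coupling with the amine-deprotonated alkyne 8 releases ynone 10, so that C4a–C4 and C4–C3 are formed around the one-carbon component. Diethylamine then adds to the β-carbon of 10 to give enaminone 11, and the ortho hydroxyl displaces the amine at that carbon by addition–elimination, which closes ring C through O1–C2 as a six-membered ring and excludes the 5-exo-dig closure that would give an aurone. The reaction type is the known palladium-catalysed carbonylative annulation of 2-iodophenols with terminal arylacetylenes and CO (a carbonylative Sonogashira coupling followed by amine-mediated cyclisation), applied here to a hexasubstituted iodophenol. It needs CO insertion to outrun direct alkynylation, which the electron-rich aryl group, the CO pressure and the absence of copper favour, and it needs closure by the right oxygen, which is secured because the only other ortho oxygen is locked in the ketal. The five-membered ketal also ties that oxygen back, so the carbon that bears palladium is less crowded than between two free alkoxy groups. No stereocentre is formed.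

**Step 7**
Reactants: 12 2-(3-benzyloxy-4-methoxyphenyl)-7,8-dimethoxy-5,6-(diphenylmethylenedioxy)chromen-4-one
Product: 13 5,6,3'-trihydroxy-7,8,4'-trimethoxyflavone (5,6-dihydroxy-2-(3-hydroxy-4-methoxyphenyl)-7,8-dimethoxychromen-4-one)
Conditions: H2 (1 atm), 10% Pd/C, THF–MeOH 1:1, rt; work-up under N2
Reagents that add atoms: none
Why: catalytic hydrogenolysis of the benzyl aryl ether and of both benzhydrylic C–O bonds of the diphenylmethylene ketal (which leaves as diphenylmethane), under which the C2=C3 bond of the flavone, part of an aryl-conjugated vinylogous ester, and the three methyl ethers should persist.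

**Compound list**
1 | 2,3-dimethoxyphenol | COc1cccc(O)c1OC | starting material
2 | 2,3-dimethoxy-1,4-benzoquinone | COC1=C(OC)C(=O)C=CC1=O | intermediate
3 | 5,6-dimethoxybenzene-1,2,4-triyl triacetate | COc1c(OC(C)=O)cc(OC(C)=O)c(OC(C)=O)c1OC | intermediate
4 | 5,6-dimethoxybenzene-1,2,4-triol | COc1c(O)cc(O)c(O)c1OC | intermediate
5 | 6,7-dimethoxy-2,2-diphenyl-1,3-benzodioxol-5-ol | COc1c(O)cc2OC(c3ccccc3)(c3ccccc3)Oc2c1OC | intermediate
6 | 4-iodo-6,7-dimethoxy-2,2-diphenyl-1,3-benzodioxol-5-ol | COc1c(O)c(I)c2OC(c3ccccc3)(c3ccccc3)Oc2c1OC | intermediate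
7 | 3-benzyloxy-4-methoxybenzaldehyde | COc1ccc(C=O)cc1OCc1ccccc1 | starting material
8 | 2-benzyloxy-4-ethynyl-1-methoxybenzene | COc1ccc(C#C)cc1OCc1ccccc1 | intermediate
9 | carbon monoxide | [C-]#[O+] | starting material
10 | 3-(3-benzyloxy-4-methoxyphenyl)-1-(5-hydroxy-6,7-dimethoxy-2,2-diphenyl-1,3-benzodioxol-4-yl)prop-2-yn-1-one | COc1ccc(C#CC(=O)c2c(O)c(OC)c(OC)c3OC(c4ccccc4)(c4ccccc4)Oc23)cc1OCc1ccccc1 | intermediate
11 | (E)-3-(3-benzyloxy-4-methoxyphenyl)-3-(diethylamino)-1-(5-hydroxy-6,7-dimethoxy-2,2-diphenyl-1,3-benzodioxol-4-yl)prop-2-en-1-one | CCN(CC)/C(=C/C(=O)c1c(O)c(OC)c(OC)c2OC(c3ccccc3)(c3ccccc3)Oc12)c1ccc(OC)c(OCc2ccccc2)c1 | intermediate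
12 | 2-(3-benzyloxy-4-methoxyphenyl)-7,8-dimethoxy-5,6-(diphenylmethylenedioxy)chromen-4-one | COc1ccc(-c2cc(=O)c3c(o2)c(OC)c(OC)c2OC(c4ccccc4)(c4ccccc4)Oc32)cc1OCc1ccccc1 | intermediate
13 | 5,6,3'-trihydroxy-7,8,4'-trimethoxyflavone | COc1ccc(-c2cc(=O)c3c(O)c(O)c(OC)c(OC)c3o2)cc1O | target

Total step count: 7. Longest linear sequence: 6 steps (steps 1, 2, 3, 4, 6, 7); step 5 is the side branch.

Steps most likely to fail:

Step 6. The arylpalladium species may couple with the alkyne before it takes up CO (leading on to a benzofuran), may lose iodine reductively, or the aroylpalladium species may be intercepted by the amine as an amide. The fallback would set out from phenol 5 and alkyne 8 and come back to the route at 12, closing ring C at C4–C4a without iodide, palladium or CO. Lithiation of 8 (n-BuLi, THF, −78 °C) and ClCO2Et would give ethyl 3-(3-benzyloxy-4-methoxyphenyl)prop-2-ynoate F1. The phenoxide of 5 (K2CO3, DMF, 80 °C) should add to the β-carbon of this ester to give the aryl enol ether ethyl 3-(3-benzyloxy-4-methoxyphenyl)-3-[(6,7-dimethoxy-2,2-diphenyl-1,3-benzodioxol-5-yl)oxy]prop-2-enoate F2, and LiOH (THF–H2O) would give the corresponding prop-2-enoic acid F3. Intramolecular Friedel–Crafts acylation ((COCl)2, cat. DMF, then SnCl4, CH2Cl2, −78 to 0 °C) at the single free ring carbon would then give 12; the push–pull double bond should isomerise under the Lewis acid, so both geometric isomers can close.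

Step 4. The iodinating agent may oxidise the para-alkoxyphenol (quinone formation with loss of the ketal) instead of substituting it. The fallback would set out from 5 and come back to the route at 10. Magnesium-mediated ortho-formylation (MgCl2, Et3N, paraformaldehyde, MeCN, reflux) would give 5-hydroxy-6,7-dimethoxy-2,2-diphenyl-1,3-benzodioxole-4-carbaldehyde F4. Addition of the lithium acetylide of 8 (2.2 equiv, THF, −78 °C) would give racemic 3-(3-benzyloxy-4-methoxyphenyl)-1-(5-hydroxy-6,7-dimethoxy-2,2-diphenyl-1,3-benzodioxol-4-yl)prop-2-yn-1-ol F5, and MnO2 (CH2Cl2, rt) would oxidise this to ynone 10, which Et2NH alone should close to 12 as in the second half of step 6.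

Step 3. The triol may be oxidised by air, and its very nucleophilic free ring carbon may be benzhydrylated by the dichloride at 170 °C. The fallback would set out from 1 and come back to the route at 5, building the ketal before the fifth oxygen is introduced. Ortho-formylation of 1 (MgCl2, Et3N, paraformaldehyde) would give 2-hydroxy-3,4-dimethoxybenzaldehyde F6, Dakin oxidation (H2O2, aq NaOH) would give 3,4-dimethoxybenzene-1,2-diol F7, and ketalisation with Ph2CCl2 (neat, 160 °C) would give 4,5-dimethoxy-2,2-diphenyl-1,3-benzodioxole F8. Vilsmeier formylation (POCl3, DMF), expected para to the ring oxygen and ortho to the terminal methoxy group, would give 6,7-dimethoxy-2,2-diphenyl-1,3-benzodioxole-5-carbaldehyde F9. Baeyer–Villiger oxidation (mCPBA, CH2Cl2) would give 6,7-dimethoxy-2,2-diphenyl-1,3-benzodioxol-5-yl formate F10, and hydrolysis (aq KOH, MeOH) would give 5.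

**Further compounds**
F1 | step 6 | ethyl 3-(3-benzyloxy-4-methoxyphenyl)prop-2-ynoate | CCOC(=O)C#Cc1ccc(OC)c(OCc2ccccc2)c1
F2 | step 6 | ethyl 3-(3-benzyloxy-4-methoxyphenyl)-3-[(6,7-dimethoxy-2,2-diphenyl-1,3-benzodioxol-5-yl)oxy]prop-2-enoate (E/Z mixture) | CCOC(=O)C=C(Oc1cc2OC(c3ccccc3)(c3ccccc3)Oc2c(OC)c1OC)c1ccc(OC)c(OCc2ccccc2)c1
F3 | step 6 | 3-(3-benzyloxy-4-methoxyphenyl)-3-[(6,7-dimethoxy-2,2-diphenyl-1,3-benzodioxol-5-yl)oxy]prop-2-enoic acid (E/Z mixture) | OC(=O)C=C(Oc1cc2OC(c3ccccc3)(c3ccccc3)Oc2c(OC)c1OC)c1ccc(OC)c(OCc2ccccc2)c1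
F4 | step 4 | 5-hydroxy-6,7-dimethoxy-2,2-diphenyl-1,3-benzodioxole-4-carbaldehyde | COc1c(O)c(C=O)c2OC(c3ccccc3)(c3ccccc3)Oc2c1OC
F5 | step 4 | racemic 3-(3-benzyloxy-4-methoxyphenyl)-1-(5-hydroxy-6,7-dimethoxy-2,2-diphenyl-1,3-benzodioxol-4-yl)prop-2-yn-1-ol | COc1ccc(C#CC(O)c2c(O)c(OC)c(OC)c3OC(c4ccccc4)(c4ccccc4)Oc23)cc1OCc1ccccc1
F6 | step 3 | 2-hydroxy-3,4-dimethoxybenzaldehyde | COc1ccc(C=O)c(O)c1OC
F7 | step 3 | 3,4-dimethoxybenzene-1,2-diol | COc1ccc(O)c(O)c1OC
F8 | step 3 | 4,5-dimethoxy-2,2-diphenyl-1,3-benzodioxole | COc1ccc2OC(c3ccccc3)(c3ccccc3)Oc2c1OC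
F9 | step 3 | 6,7-dimethoxy-2,2-diphenyl-1,3-benzodioxole-5-carbaldehyde | COc1c(C=O)cc2OC(c3ccccc3)(c3ccccc3)Oc2c1OC
F10 | step 3 | 6,7-dimethoxy-2,2-diphenyl-1,3-benzodioxol-5-yl formate | COc1c(OC=O)cc2OC(c3ccccc3)(c3ccccc3)Oc2c1OC
A1 | direct plan | 1-(3-benzyloxy-2-hydroxy-4-methoxyphenyl)ethanone | CC(=O)c1ccc(OC)c(OCc2ccccc2)c1O
A2 | direct plan | 1-(3-benzyloxy-2,5-dihydroxy-4-methoxyphenyl)ethanone | CC(=O)c1cc(O)c(OC)c(OCc2ccccc2)c1O
A3 | direct plan | 3-benzyloxy-4-methoxybenzoyl chloride | COc1ccc(C(=O)Cl)cc1OCc1ccccc1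
A4 | direct plan | 1-(3-benzyloxy-2,5-dihydroxy-4-methoxyphenyl)-3-(3-benzyloxy-4-methoxyphenyl)propane-1,3-dione | COc1ccc(C(=O)CC(=O)c2cc(O)c(OC)c(OCc3ccccc3)c2O)cc1OCc1ccccc1
A5 | direct plan | 6-benzyloxy-2-[3-(3-benzyloxy-4-methoxyphenyl)-3-oxopropanoyl]-5-methoxy-1,4-benzoquinone | COc1ccc(C(=O)CC(=O)C2=CC(=O)C(OC)=C(OCc3ccccc3)C2=O)cc1OCc1ccccc1
A6 | direct plan | 6-benzyloxy-2-(3-benzyloxy-4-methoxyphenyl)-5,8-dihydroxy-7-methoxychromen-4-one | COc1ccc(-c2cc(=O)c3c(O)c(OCc4ccccc4)c(OC)c(O)c3o2)cc1OCc1ccccc1
A7 | direct plan | 6-benzyloxy-2-(3-benzyloxy-4-methoxyphenyl)-5-hydroxy-7,8-dimethoxychromen-4-one | COc1ccc(-c2cc(=O)c3c(O)c(OCc4ccccc4)c(OC)c(OC)c3o2)cc1OCc1ccccc1
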